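**Plan**

- Retrosynthesis: the ring B allylic alcohol is traced back to a cyclohexene whose C=C lies one position over and whose second C–O is absent (ene transposition), and a ketone is placed on ring A next to the quaternary carbon. The two ring B bonds that leave the ring A/B fusion carbons (fusion CH to the CH3-bearing ring B carbon, and quaternary C to the neighbouring CH–O) are then cut together as a [4+2] retron, which also opens ring C.
- Enabling feature: in ring B (the cyclohexene) the two fusion carbons shared with ring A (the CH and the C–CH3) form a dienophile pair. The other four ring B carbons [C(CH3), the sp2 carbon that carries the ring C CH2, and the two CH–O carbons] are a 1-oxy-1,3-diene once the double bond is moved back. The eleven-membered ring C joins the inner diene carbon to the ring A carbon beside the dienophile, so one type 2 intramolecular Diels–Alder reaction closes rings B and C together.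
- Further cuts: C(=CH2)–CH(OAc) (Nozaki–Hiyama–Kishi reaction) into a ring A iodoalkene and a chain aldehyde; chain CH2–C(=CHCH3) (B-alkyl Suzuki–Miyaura coupling).
- Forward order: the chain is built (steps 1–5); ring A is bought as a silyloxy cyclopentenone and elaborated (steps 6–9); chain and ring A are joined (step 10); rings C and B are closed in one operation (step 14); the activating ketone is removed (step 15); the alkene is shifted with introduction of the last oxygen (step 16).
- Stereochemistry: the CH–CH3 center comes from (R)-β-citronellene; the ring A CH from the bought (R)-silyloxy enone by anti conjugate addition; CH–OAc from ligand-controlled addition to the aldehyde; the fusion CH, the quaternary carbon and the adjacent CH–O from substrate control in the cycloaddition; the last CH–OH from a face-selective ene reaction.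

Key step: step 14

Assumption: (R)-β-citronellene, (R)-4-(tert-butyldimethylsilyloxy)cyclopent-2-en-1-one, pent-3-yn-1-ol and a stock solution of [1-(trimethylsilyl)vinyl]magnesium bromide are taken as purchasable. Ring A is the cyclopentane, ring B the cyclohexene and ring C the eleven-membered carbocycle.

**Step 1**
Reactants: 1 pent-3-yn-1-ol
Product: 3 (Z)-3-iodopent-3-en-1-ol, via vinylstannane 2 (not isolated)
Conditions: Bu3SnH, [Cp*RuCl]4 (cat.), CH2Cl2, rt; then I2, CH2Cl2, 0 °C
Reagents that add atoms: iodine ([I][I])
Why: Hydroxyl-directed ruthenium-catalysed trans-hydrostannation should place tin on the alkyne carbon nearer the OH with H anti to it, and iododestannylation with retention then gives the iodoalkene with I cis to CH3, the geometry needed later for the E-ethylidene group.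

**Step 2**
Reactants: 3 (Z)-3-iodopent-3-en-1-ol
Product: 4 (Z)-tert-butyl[(3-iodopent-3-en-1-yl)oxy]diphenylsilane
Conditions: TBDPSCl, imidazole, CH2Cl2, rt
Reagents that add atoms: tert-butyl(chloro)diphenylsilane (CC(C)(C)[Si](Cl)(c1ccccc1)c1ccccc1)
Why: Standard silylation of a primary alcohol; the robust TBDPS ether is chosen to survive the acetal hydrolysis of step 5.

**Step 3**
Reactants: 5 (R)-β-citronellene [(3R)-3,7-dimethylocta-1,6-diene]
Product: 7 (R)-6,6-dimethoxy-3-methylhex-1-ene, via aldehyde 6 (not isolated)
Conditions: O3 (1 equiv), CH2Cl2–MeOH, −78 °C; Me2S; then TsOH·H2O (cat.), rt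
Reagents that add atoms: methanol (CO)
Why: Ozonolysis should take the electron-rich trisubstituted alkene much faster than the vinyl group, and acid-catalysed acetalisation in methanol masks the aldehyde for the hydroboration; the methyl stereocenter is not touched.

**Step 4**
Reactants: 7 (R)-6,6-dimethoxy-3-methylhex-1-ene; 4 (Z)-tert-butyl[(3-iodopent-3-en-1-yl)oxy]diphenylsilane
Product: 9 tert-butyl{[(3E,6S)-3-ethylidene-9,9-dimethoxy-6-methylnonyl]oxy}diphenylsilane, via B-alkyl-9-BBN 8 (not isolated)
Conditions: 9-BBN, THF, 0 °C → rt; then 4, PdCl2(dppf) (cat.), AsPh3, Cs2CO3, DMF–H2O, rt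
Reagents that add atoms: none
Why: B-alkyl Suzuki–Miyaura coupling: 9-BBN hydroborates the vinyl group at its terminus and the alkyl group is transferred to the iodoalkene with retention, which fixes the ethylidene CH3 cis to the new CH2.

**Step 5**
Reactants: 9 tert-butyl{[(3E,6S)-3-ethylidene-9,9-dimethoxy-6-methylnonyl]oxy}diphenylsilane
Product: 10 (4S,7E)-9-[(tert-butyldiphenylsilyl)oxy]-7-ethylidene-4-methylnonanal
Conditions: PPTS (cat.), acetone–H2O, 50 °C
Reagents that add atoms: water (O)
Why: Mild acid-catalysed hydrolysis of the dimethyl acetal, which the TBDPS ether and the trisubstituted alkene should tolerate.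

**Step 6**
Reactants: 11 (R)-4-[(tert-butyldimethylsilyl)oxy]cyclopent-2-en-1-one
Product: 13 (R)-4-[1-(trimethylsilyl)ethenyl]cyclopent-2-en-1-one, via β-silyloxy ketone 12 (not isolated)
Conditions: [1-(trimethylsilyl)vinyl]MgBr, CuBr·SMe2 (cat.), THF, −78 °C; H2O; then DBU, CH2Cl2, 0 °C
Reagents that add atoms: [1-(trimethylsilyl)vinyl]magnesium bromide (C=C([Mg]Br)[Si](C)(C)C)
Why: Copper-catalysed conjugate addition should occur anti to the silyloxy group, which is then lost by E1cB elimination, so the one bought stereocenter is relayed to the ring A carbon that will carry ring C.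

**Step 7**
Reactants: 13 (R)-4-[1-(trimethylsilyl)ethenyl]cyclopent-2-en-1-one
Product: 14 (R)-2-iodo-4-[1-(trimethylsilyl)ethenyl]cyclopent-2-en-1-one
Conditions: I2, pyridine, CH2Cl2, 0 °C → rt
Reagents that add atoms: iodine ([I][I])
Why: α-Iodination of a cyclic enone by conjugate addition of pyridine, iodination of the enolate and elimination; the stereocenter is not involved.

**Step 8**
Reactants: 14 (R)-2-iodo-4-[1-(trimethylsilyl)ethenyl]cyclopent-2-en-1-one
Product: 15 (R)-2-methyl-4-[1-(trimethylsilyl)ethenyl]cyclopent-2-en-1-one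
Conditions: Me4Sn, Pd2(dba)3 (cat.), AsPh3, CuI (cat.), NMP, 60 °C
Reagents that add atoms: tetramethylstannane (C[Sn](C)(C)C)
Why: Stille coupling of an α-iodo enone under neutral conditions, which should avoid base-induced migration of the doubly allylic ring hydrogen.

**Step 9**
Reactants: 15 (R)-2-methyl-4-[1-(trimethylsilyl)ethenyl]cyclopent-2-en-1-one
Product: 16 (R)-4-(1-iodoethenyl)-2-methylcyclopent-2-en-1-one
Conditions: NIS, MeCN, 0 °C → rt, dark
Reagents that add atoms: N-iodosuccinimide (O=C1CCC(=O)N1I)
Why: Electrophilic ipso-iododesilylation of the 1,1-disubstituted vinylsilane through the β-silyl cation; the electron-poor enone alkene should not react.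

**Step 10**
Reactants: 10 (4S,7E)-9-[(tert-butyldiphenylsilyl)oxy]-7-ethylidene-4-methylnonanal; 16 (R)-4-(1-iodoethenyl)-2-methylcyclopent-2-en-1-one
Product: 17 (4R)-4-[(3R,6S,9E)-11-[(tert-butyldiphenylsilyl)oxy]-9-ethylidene-3-hydroxy-6-methylundec-1-en-2-yl]-2-methylcyclopent-2-en-1-one
Conditions: CrCl2, NiCl2 (cat.), chiral oxazoline–sulfonamide ligand [N-(2-(4-isopropyl-4,5-dihydrooxazol-2-yl)-6-methylphenyl)methanesulfonamide, the enantiomer that leads to the R carbinol], Et3N, THF, rt
Reagents that add atoms: none
Why: Nozaki–Hiyama–Kishi reaction: the alkenylchromium species adds only to the aldehyde (ketone, enone and silyl ether are tolerated), and the new carbinol center is set by the chiral ligand on chromium.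

**Step 11**
Reactants: 17 (4R)-4-[(3R,6S,9E)-11-[(tert-butyldiphenylsilyl)oxy]-9-ethylidene-3-hydroxy-6-methylundec-1-en-2-yl]-2-methylcyclopent-2-en-1-one
Product: 18 (3R,6S,9E)-11-[(tert-butyldiphenylsilyl)oxy]-9-ethylidene-6-methyl-2-[(1R)-3-methyl-4-oxocyclopent-2-en-1-yl]undec-1-en-3-yl acetate
Conditions: Ac2O, pyridine, DMAP (cat.), CH2Cl2, 0 °C
Reagents that add atoms: acetic anhydride (CC(=O)OC(C)=O)
Why: Acylation of the secondary allylic alcohol with retention; the acetate of the target is installed here because no later step uses a nucleophile, a hydride strong enough to cleave it or a palladium catalyst.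

**Step 12**
Reactants: 18 (3R,6S,9E)-11-[(tert-butyldiphenylsilyl)oxy]-9-ethylidene-6-methyl-2-[(1R)-3-methyl-4-oxocyclopent-2-en-1-yl]undec-1-en-3-yl acetate
Product: 19 (3R,6S,9E)-9-ethylidene-11-hydroxy-6-methyl-2-[(1R)-3-methyl-4-oxocyclopent-2-en-1-yl]undec-1-en-3-yl acetate
Conditions: HF·pyridine, pyridine, THF, 0 °C → rt
Reagents that add atoms: none
Why: Buffered fluoride cleavage of the primary silyl ether, which should leave the acetate and the enone untouched.

**Step 13**
Reactants: 19 (3R,6S,9E)-9-ethylidene-11-hydroxy-6-methyl-2-[(1R)-3-methyl-4-oxocyclopent-2-en-1-yl]undec-1-en-3-yl acetate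
Product: 21 (3R,6S,9E,10E)-11-[(tert-butyldimethylsilyl)oxy]-9-ethylidene-6-methyl-2-[(1R)-3-methyl-4-oxocyclopent-2-en-1-yl]undeca-1,10-dien-3-yl acetate, via aldehyde 20 (not isolated)
Conditions: Dess–Martin periodinane, CH2Cl2, 0 °C; filtration; then TBSOTf (1.1 equiv), Et3N, CH2Cl2, −78 °C
Reagents that add atoms: tert-butyldimethylsilyl trifluoromethanesulfonate (CC(C)(C)[Si](C)(C)OS(=O)(=O)C(F)(F)F)
Why: Dess–Martin oxidation gives the β,γ-unsaturated aldehyde, whose doubly activated CH2 should be silylated (soft enolisation) at a temperature at which the conjugated cyclopentenone is not enolised; the E enol ether is favoured because the Z isomer suffers allylic strain against the ethylidene-bearing carbon.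

**Step 14**
Reactants: 21 (3R,6S,9E,10E)-11-[(tert-butyldimethylsilyl)oxy]-9-ethylidene-6-methyl-2-[(1R)-3-methyl-4-oxocyclopent-2-en-1-yl]undeca-1,10-dien-3-yl acetate
Product: 22 tricyclic keto silyl ether (Diels–Alder adduct): ring A cyclopentanone cis-fused to ring B cyclohexene with a bridgehead C=CH, bridged by the eleven-membered ring C; OTBS anti to the angular CH3; ring B CH(CH3) with CH3 syn to OTBS; exocyclic methylene and (R)-acetate in ring C
Conditions: Tf2NH (10 mol%), CH2Cl2, 1 mM (slow addition of 21), −78 → −40 °C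
Reagents that add atoms: none
Why: Triflimide converts a trace of 21 into tert-butyldimethylsilyl triflimide, which activates the enone carbonyl; the CH(CH3) terminus of the silyl dienol ether (C-4 of the diene) bonds to the enone β-carbon, the transient ring A silyl enol ether closes onto the silyl-oxocarbenium carbon, and the silyl cation passes on to the next enone, so the overall event is an asynchronous [4+2] cycloaddition at its Mukaiyama–Michael/aldol limit. The closest known reaction types are the triflimide-catalysed Diels–Alder reaction of silyloxy dienes with hindered α-substituted cycloalkenones and the type 2 intramolecular Diels–Alder reaction of dienes tethered at an inner carbon, which gives bridged bicycles with a bridgehead alkene. The first bond closes ring C in the bridged mode as an eleven-membered ring (11-exo-trig at the enone) and the second closes ring B as a six-membered ring (6-exo-trig at the oxocarbenium carbon), cis-fused to ring A. The fusion CH is set by attack on the enone face anti to the side chain on the neighbouring ring A stereocenter, the quaternary carbon by the cis (suprafacial) fusion, the C–OTBS carbon by the endo arrangement of the 1E enol ether over the ring A carbonyl (OTBS anti to the angular CH3), and the CH(CH3) carbon by the E-ethylidene geometry (CH3 syn to OTBS, H on the convex face, as step 16 requires). The step needs ortho regiochemistry, secured by the 1-silyloxy donor, which makes C-4 the nucleophilic diene terminus and the β-carbon its electrophilic partner, and ring closure in preference to oligomerisation, secured by high dilution with slow addition and helped by the inner substituent of the diene, which raises the s-cis population.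

**Step 15**
Reactants: 22 tricyclic keto silyl ether (Diels–Alder adduct)
Product: 24 deoxygenated tricycle (ring A CH2 in place of C=O; otherwise as 22), via tosylhydrazone 23 (not isolated)
Conditions: TsNHNH2, AcOH (cat.), MeOH, 60 °C; then catecholborane, CHCl3, 0 °C; NaOAc·3H2O, 60 °C
Reagents that add atoms: none
Why: Tosylhydrazone reduction with catecholborane: hydroboration of C=N, loss of sulfinate and of N2 from the diazene replace C=O by CH2 under conditions mild enough for the acetate and the silyl ether; the α-carbon is quaternary, so neither epimerisation nor β-elimination of the silyloxy group can occur.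

**Step 16**
Reactants: 24 deoxygenated tricycle
Product: 26 mono-TBS ether of the target diol (OTBS on the carbinol next to the quaternary carbon, free allylic OH, tetrasubstituted ring B alkene), via allylic hydroperoxide 25 (not isolated)
Conditions: O2, tetraphenylporphyrin (cat.), visible light, CH2Cl2, −20 °C; then PPh3
Reagents that add atoms: dioxygen (O=O)
Why: Schenck ene reaction: singlet oxygen should attack the trisubstituted ring B alkene (the 1,1-disubstituted alkene is far less reactive) on the face opposite to the allylic OTBS and CH3 groups, bond to the CH carbon and remove the pseudo-axial hydrogen of the CH(CH3) carbon on that same face (cis effect), which sets the new carbinol anti to the OTBS carbon and moves the double bond into its final tetrasubstituted position; PPh3 reduces the hydroperoxide.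

**Step 17**
Reactants: 26 mono-TBS ether of the target diol
Product: 27 CNP0192310.2 (target)
Conditions: HF·pyridine, THF, 0 °C → rt
Reagents that add atoms: none
Why: Fluoride cleavage of the hindered secondary silyl ether under buffered acidic conditions, which should not move or cleave the acetate.

**Compound list**

1 | pent-3-yn-1-ol | CC#CCCO | starting material
2 | (Z)-3-(tributylstannyl)pent-3-en-1-ol | C/C=C(\[Sn](CCCC)(CCCC)CCCC)CCO | intermediate
3 | (Z)-3-iodopent-3-en-1-ol | C/C=C(\I)CCO | intermediate
4 | (Z)-tert-butyl[(3-iodopent-3-en-1-yl)oxy]diphenylsilane | C/C=C(\I)CCO[Si](c1ccccc1)(c1ccccc1)C(C)(C)C | intermediate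
5 | (R)-β-citronellene, (3R)-3,7-dimethylocta-1,6-diene | CC(C)=CCC[C@@H](C)C=C | starting material
6 | (R)-4-methylhex-5-enal | O=CCC[C@@H](C)C=C | intermediate
7 | (R)-6,6-dimethoxy-3-methylhex-1-ene | COC(OC)CC[C@@H](C)C=C | intermediate
8 | 9-[(3S)-6,6-dimethoxy-3-methylhexyl]-9-borabicyclo[3.3.1]nonane | COC(OC)CC[C@@H](C)CCB1C2CCCC1CCC2 | intermediate
9 | tert-butyl{[(3E,6S)-3-ethylidene-9,9-dimethoxy-6-methylnonyl]oxy}diphenylsilane | COC(OC)CC[C@@H](C)CC/C(=C\C)CCO[Si](c1ccccc1)(c1ccccc1)C(C)(C)C | intermediate
10 | (4S,7E)-9-[(tert-butyldiphenylsilyl)oxy]-7-ethylidene-4-methylnonanal | O=CCC[C@@H](C)CC/C(=C\C)CCO[Si](c1ccccc1)(c1ccccc1)C(C)(C)C | intermediate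
11 | (R)-4-[(tert-butyldimethylsilyl)oxy]cyclopent-2-en-1-one | O=C1C=C[C@H](O[Si](C)(C)C(C)(C)C)C1 | starting material
12 | (3R,4R)-4-[(tert-butyldimethylsilyl)oxy]-3-[1-(trimethylsilyl)ethenyl]cyclopentan-1-one (trans) | C=C([C@@H]1CC(=O)C[C@H]1O[Si](C)(C)C(C)(C)C)[Si](C)(C)C | intermediate
13 | (R)-4-[1-(trimethylsilyl)ethenyl]cyclopent-2-en-1-one | C=C([C@@H]1CC(=O)C=C1)[Si](C)(C)C | intermediate
14 | (R)-2-iodo-4-[1-(trimethylsilyl)ethenyl]cyclopent-2-en-1-one | C=C([C@@H]1CC(=O)C(I)=C1)[Si](C)(C)C | intermediate
15 | (R)-2-methyl-4-[1-(trimethylsilyl)ethenyl]cyclopent-2-en-1-one | C=C([C@@H]1CC(=O)C(C)=C1)[Si](C)(C)C | intermediate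
16 | (R)-4-(1-iodoethenyl)-2-methylcyclopent-2-en-1-one | C=C(I)[C@@H]1CC(=O)C(C)=C1 | intermediate
17 | (4R)-4-[(3R,6S,9E)-11-[(tert-butyldiphenylsilyl)oxy]-9-ethylidene-3-hydroxy-6-methylundec-1-en-2-yl]-2-methylcyclopent-2-en-1-one | C=C([C@@H]1CC(=O)C(C)=C1)[C@H](O)CC[C@@H](C)CC/C(=C\C)CCO[Si](c1ccccc1)(c1ccccc1)C(C)(C)C | intermediate
18 | (3R,6S,9E)-11-[(tert-butyldiphenylsilyl)oxy]-9-ethylidene-6-methyl-2-[(1R)-3-methyl-4-oxocyclopent-2-en-1-yl]undec-1-en-3-yl acetate | C=C([C@@H]1CC(=O)C(C)=C1)[C@H](OC(C)=O)CC[C@@H](C)CC/C(=C\C)CCO[Si](c1ccccc1)(c1ccccc1)C(C)(C)C | intermediate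
19 | (3R,6S,9E)-9-ethylidene-11-hydroxy-6-methyl-2-[(1R)-3-methyl-4-oxocyclopent-2-en-1-yl]undec-1-en-3-yl acetate | C=C([C@@H]1CC(=O)C(C)=C1)[C@H](OC(C)=O)CC[C@@H](C)CC/C(=C\C)CCO | intermediate
20 | (3R,6S,9E)-9-ethylidene-6-methyl-2-[(1R)-3-methyl-4-oxocyclopent-2-en-1-yl]-11-oxoundec-1-en-3-yl acetate | C=C([C@@H]1CC(=O)C(C)=C1)[C@H](OC(C)=O)CC[C@@H](C)CC/C(=C\C)CC=O | intermediate
21 | (3R,6S,9E,10E)-11-[(tert-butyldimethylsilyl)oxy]-9-ethylidene-6-methyl-2-[(1R)-3-methyl-4-oxocyclopent-2-en-1-yl]undeca-1,10-dien-3-yl acetate | C=C([C@@H]1CC(=O)C(C)=C1)[C@H](OC(C)=O)CC[C@@H](C)CC/C(=C\C)/C=C/O[Si](C)(C)C(C)(C)C | intermediate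
22 | tricyclic keto silyl ether (Diels–Alder adduct; cis-fused rings A/B, ring C bridging, OTBS anti to angular CH3, ring B CH3 syn to OTBS) | C=C1[C@H](OC(C)=O)CC[C@@H](C)CCC=2[C@@H](C)[C@H]3[C@H]1CC(=O)[C@@]3(C)[C@@H](O[Si](C)(C)C(C)(C)C)C2 | intermediate
23 | tosylhydrazone of 22 | C=C1[C@H](OC(C)=O)CC[C@@H](C)CCC=2[C@@H](C)[C@H]3[C@H]1CC(=NNS(=O)(=O)c4ccc(C)cc4)[C@@]3(C)[C@@H](O[Si](C)(C)C(C)(C)C)C2 | intermediate
24 | deoxygenated tricycle (ring A CH2 in place of C=O of 22) | C=C1[C@H](OC(C)=O)CC[C@@H](C)CCC=2[C@@H](C)[C@H]3[C@H]1CC[C@@]3(C)[C@@H](O[Si](C)(C)C(C)(C)C)C2 | intermediate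
25 | allylic hydroperoxide (OOH syn to the angular CH3, anti to OTBS; tetrasubstituted ring B alkene) | C=C1[C@H](OC(C)=O)CC[C@@H](C)CCC2=C(C)[C@H]3[C@H]1CC[C@@]3(C)[C@@H](O[Si](C)(C)C(C)(C)C)[C@@H]2OO | intermediate
26 | mono-TBS ether of the target diol | C=C1[C@H](OC(C)=O)CC[C@@H](C)CCC2=C(C)[C@H]3[C@H]1CC[C@@]3(C)[C@@H](O[Si](C)(C)C(C)(C)C)[C@@H]2O | intermediate
27 | CNP0192310.2 (tricyclic diol mono-acetate) | C=C1[C@H](OC(C)=O)CC[C@@H](C)CCC2=C(C)[C@H]3[C@H]1CC[C@@]3(C)[C@@H](O)[C@@H]2O | target

**Total step count:** 17. **Longest linear sequence:** 12 steps (steps 6 to 17, from 11).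

**Steps most likely to fail**

Step 14. The closure of the eleven-membered ring may be outrun by intermolecular cycloaddition and oligomerisation. The first bond may also form from an s-trans diene conformer, so that ring B cannot close, and the silyl Lewis acid may ionise the allylic acetate. The fallback makes ring B bimolecularly and closes ring C afterwards; it sets out from 5, 4 and 16 and comes back at 22. (R)-β-Citronellene 5 would be hydroborated at its vinyl group with 9-BBN to the borane F1 and coupled with 4 as in step 4 to the TBDPS ether F2. Desilylation (HF·pyridine) would give the alcohol F3, Dess–Martin oxidation the aldehyde F4, and silylation as in step 13 the silyl dienol ether F5, which carries the isopropylidene group as a latent aldehyde. Intermolecular [4+2] cycloaddition of F5 with the iodoalkene 16 (Tf2NH cat., CH2Cl2, −78 °C) should give the cis-hydrindanone F6 in the same regio- and stereochemical sense as step 14 (ortho, endo, anti to the iodoethenyl group). Ozonolysis of the electron-rich isopropylidene group (1 equiv O3; Me2S) would give the aldehyde F7. An intramolecular Nozaki–Hiyama–Kishi reaction under high dilution (CrCl2, NiCl2 cat., the ligand of step 10) would then close ring C to the macrocyclic allylic alcohol F8, and acetylation as in step 11 gives 22.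

Step 16. Hydrogen abstraction may occur from the ring C CH2 beside the alkene instead of from the ring B CH(CH3), oxygen may attack the wrong face, and the new tetrasubstituted alkene may be photo-oxygenated further. The fallback replaces the ene reaction by epoxide opening and a stereoelectronically controlled elimination; it sets out from 24 and comes back at 27. Epoxidation of 24 (mCPBA, NaHCO3, CH2Cl2, 0 °C) should take the trisubstituted ring B alkene from the face anti to OTBS and give the epoxide F9. Acid-catalysed hydrolysis (HClO4 cat., THF–H2O) opens it at the tertiary carbon with inversion to the trans-diol F10, and TESCl/imidazole silylates only the secondary hydroxyl to give the TES ether F11. Dehydration of the tertiary alcohol with POCl3 in pyridine (anti E2) should give the bis-silyl ether F12: the ring hydrogen on the CH(CH3) carbon is the one anti-periplanar to the activated C–O bond and leads to the more substituted alkene. HF·pyridine then removes both silyl groups to give 27.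

Step 10. Facial selectivity in the addition to the aldehyde may be poor if the ligand control is eroded by the neighbouring ring A stereocenter. The fallback secures the carbinol center by convergence instead of ligand control; it sets out from 10 and 16 and comes back at 18. The coupling would be run without the chiral ligand (CrCl2, NiCl2 cat., DMSO) to give 17 together with its carbinol epimer F13, and the two separated. 17 continues through step 11, and F13 is converted into the same acetate 18 by Mitsunobu inversion with acetic acid (PPh3, DIAD, THF).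

**Further compounds**

F1 | step 14 | 9-[(3S)-3,7-dimethyloct-6-en-1-yl]-9-borabicyclo[3.3.1]nonane | CC(C)=CCC[C@@H](C)CCB1C2CCCC1CCC2
F2 | step 14 | tert-butyl{[(3E,6R)-3-ethylidene-6,10-dimethylundec-9-en-1-yl]oxy}diphenylsilane | CC(C)=CCC[C@@H](C)CC/C(=C\C)CCO[Si](c1ccccc1)(c1ccccc1)C(C)(C)C
F3 | step 14 | (3E,6R)-3-ethylidene-6,10-dimethylundec-9-en-1-ol | CC(C)=CCC[C@@H](C)CC/C(=C\C)CCO
F4 | step 14 | (3E,6R)-3-ethylidene-6,10-dimethylundec-9-enal | CC(C)=CCC[C@@H](C)CC/C(=C\C)CC=O
F5 | step 14 | tert-butyl{[(1E,3E,6R)-3-ethylidene-6,10-dimethylundeca-1,9-dien-1-yl]oxy}dimethylsilane | CC(C)=CCC[C@@H](C)CC/C(=C\C)/C=C/O[Si](C)(C)C(C)(C)C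
F6 | step 14 | cis-hydrindanone adduct (rings A/B) with 1-iodoethenyl group on ring A and isopropylidene-terminated chain on ring B | C=C(I)[C@@H]1CC(=O)[C@@]2(C)[C@@H](O[Si](C)(C)C(C)(C)C)C=C(CC[C@H](C)CCC=C(C)C)[C@@H](C)[C@@H]12
F7 | step 14 | aldehyde from F6 (chain terminus CHO) | C=C(I)[C@@H]1CC(=O)[C@@]2(C)[C@@H](O[Si](C)(C)C(C)(C)C)C=C(CC[C@H](C)CCC=O)[C@@H](C)[C@@H]12
F8 | step 14 | macrocyclic allylic alcohol (22 with OH in place of OAc) | C=C1[C@H](O)CC[C@@H](C)CCC=2[C@@H](C)[C@H]3[C@H]1CC(=O)[C@@]3(C)[C@@H](O[Si](C)(C)C(C)(C)C)C2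
F9 | step 16 | ring B epoxide of 24 (oxygen anti to OTBS) | C=C1[C@H](OC(C)=O)CC[C@@H](C)CC[C@@]2(O4)[C@@H](C)[C@H]3[C@H]1CC[C@@]3(C)[C@@H](O[Si](C)(C)C(C)(C)C)[C@@H]24
F10 | step 16 | trans-diol from F9 (tertiary OH syn to OTBS, secondary OH anti) | C=C1[C@H](OC(C)=O)CC[C@@H](C)CC[C@]2(O)[C@@H](C)[C@H]3[C@H]1CC[C@@]3(C)[C@@H](O[Si](C)(C)C(C)(C)C)[C@@H]2O
F11 | step 16 | secondary TES ether of F10 | C=C1[C@H](OC(C)=O)CC[C@@H](C)CC[C@]2(O)[C@@H](C)[C@H]3[C@H]1CC[C@@]3(C)[C@@H](O[Si](C)(C)C(C)(C)C)[C@@H]2O[Si](CC)(CC)CC
F12 | step 16 | TBS/TES bis-silyl ether of the target diol | C=C1[C@H](OC(C)=O)CC[C@@H](C)CCC2=C(C)[C@H]3[C@H]1CC[C@@]3(C)[C@@H](O[Si](C)(C)C(C)(C)C)[C@@H]2O[Si](CC)(CC)CC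
F13 | step 10 | (3S)-carbinol epimer of 17 | C=C([C@@H]1CC(=O)C(C)=C1)[C@@H](O)CC[C@@H](C)CC/C(=C\C)CCO[Si](c1ccccc1)(c1ccccc1)C(C)(C)C
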